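**Strategy.** Numbering: C1 lactone carbonyl, C3 peroxy CH, C4 methyl-bearing fusion carbon, C5 ring CH2, C6 chain-bearing peroxy carbon. The 1,2-dioxane ring is cut (3+3) into the C6–O–O unit, a racemic propargylic hydroperoxy ketal, and the C3–C4–C5 unit of (E)-4-methylpenta-2,4-dienal. In one flask an amine-catalysed oxa-Michael addition joins the peroxide oxygen to C3 and sets its configuration; TMSOTf then ionises the ketal and the isopropenyl π bond closes C5–C6 through a chair (peroxy-Prins), the C4 cation being captured by the aldehyde oxygen as the cis-fused five-membered ring. The step exploits the 1,3-relation of electrophilic C3 and nucleophilic C5 across C4 of the dioxane ring. Oxidation and alkyne saturation finish the synthesis.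

Key step: step 5

Assumption: (10-bromodecyl)benzene is taken as a catalogue compound.
Remark: the descriptor of the chain-bearing carbon (locant 3 in the ring names, C6 in the text) changes from R (12, 13) to S (14) only because the CIP rank of the side chain changes on saturation; the spatial arrangement is the same.

Step 1
Reactants: 1 (10-bromodecyl)benzene; 2 lithium acetylide–ethylenediamine complex (LiC≡CH·H2NCH2CH2NH2)
Product: 3 12-phenyldodec-1-yne
Conditions: DMSO, 0 °C → rt
Reagents that add atoms: none
Why: SN2 displacement of the primary bromide by lithium acetylide (acetylide alkylation) should give the terminal alkyne; no stereocentre is involved.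

Step 2
Reactants: 3 12-phenyldodec-1-yne; 4 N-methoxy-N-methylacetamide
Product: 5 14-phenyltetradec-3-yn-2-one
Conditions: n-BuLi, THF, −78 °C; then 4, −78 → 0 °C; 1 M HCl
Reagents that add atoms: none
Why: The lithium acetylide should add once to the Weinreb amide, whose chelated tetrahedral adduct collapses only on work-up (Weinreb ketone synthesis), so the ynone forms without over-addition.

Step 3
Reactants: 5 14-phenyltetradec-3-yn-2-one
Product: 7 2-hydroperoxy-2-methoxy-14-phenyltetradec-3-yne (racemic), via dimethyl ketal 6 (not isolated)
Conditions: HC(OMe)3, MeOH, CSA (cat.), rt; then H2O2 (ethereal), 0 °C; NaHCO3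
Reagents that add atoms: trimethyl orthoformate, COC(OC)OC; hydrogen peroxide, OO
Why: Orthoformate-driven ketalization followed by acid-catalysed exchange of one methoxy group for hydrogen peroxide through the propargylic oxocarbenium ion (ketal perhydrolysis) should give the α-methoxy hydroperoxide, whose racemic centre is erased in step 5.

Step 4
Reactants: 8 methacrolein; 9 (triphenylphosphoranylidene)acetaldehyde
Product: 10 (2E)-4-methylpenta-2,4-dienal
Conditions: toluene, 80 °C (8 in excess)
Reagents that add atoms: none
Why: Wittig olefination of the aldehyde with the stabilised formyl ylide should give the two-carbon-extended enal with (E) geometry, as expected for a stabilised ylide.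

Step 5
Reactants: 7 2-hydroperoxy-2-methoxy-14-phenyltetradec-3-yne; 10 (2E)-4-methylpenta-2,4-dienal
Product: 12 (3R,4aR,7aR)-6-methoxy-3,4a-dimethyl-3-(12-phenyldodec-1-yn-1-yl)hexahydro-3H-furo[3,2-c][1,2]dioxine (both anomers), via β-peroxy aldehyde 11 (not isolated)
Conditions: (R)-2-{bis[3,5-bis(trifluoromethyl)phenyl](trimethylsilyloxy)methyl}pyrrolidine (10 mol%), PhCO2H (10 mol%), toluene, −20 °C; evaporate; then TMSOTf (0.3 equiv), CH2Cl2, −78 °C; Et3N
Reagents that add atoms: none
Why: Iminium activation of 10 by the (R)-configured amine, whose diarylsilyloxymethyl group blocks the Si face of C3, should let the hydroperoxide oxygen of 7 add 1,4 to the Re face and give (3R)-11 after hydrolysis, the known amine-catalysed asymmetric β-peroxidation of enals with α-alkoxyalkyl hydroperoxides. TMSOTf then removes the ketal methoxy group, and the peroxycarbenium ion is attacked by the 1,1-disubstituted alkene in a 6-endo-trig, Markovnikov cyclization through a chair (peroxy-Prins, the known Lewis-acid cyclization of unsaturated monoperoxy ketals), which closes the 1,2-dioxane and forms C5–C6. The tertiary C4 cation is captured by the aldehyde oxygen of the equatorial C3 side chain, a five-membered closure that can only be cis-fused, and the resulting oxocarbenium ion takes methoxide back from MeOTMS, regenerating TMSOTf. C3 is set by the catalyst; C6 by the chair, in which the C3 side chain is equatorial, the methyl group lies anti to the O–O bond (pseudoequatorial) and the slim alkynyl group syn (pseudoaxial); C4 by the tether; both epimers of the ketal carbon of 7 converge because that centre is ionised. The step needs 1,4- rather than 1,6-addition and protonation of the enamine rather than its attack on the O–O bond (acid co-catalyst, low temperature, bulky tertiary hydroperoxide), and ionization at the methoxy rather than the peroxy oxygen (the more basic ether oxygen is silylated).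

Step 6
Reactants: 12 cyclic methyl acetal
Product: 13 (3R,4aR,7aR)-3,4a-dimethyl-3-(12-phenyldodec-1-yn-1-yl)tetrahydro-3H-furo[3,2-c][1,2]dioxin-6(4H)-one
Conditions: CrO3, H2SO4, acetone/H2O, 0 °C
Reagents that add atoms: water, O
Why: In the Jones oxidation the aqueous acid should hydrolyse the cyclic methyl acetal to the lactol and CrO3 oxidise it to the γ-lactone, conditions under which the dialkyl peroxide, the alkyne and the three stereocentres should be unaffected.

Step 7
Reactants: 13 alkynyl peroxylactone
Product: 14 plakortolide K, (3S,4aR,7aR)-3,4a-dimethyl-3-(12-phenyldodecyl)tetrahydro-3H-furo[3,2-c][1,2]dioxin-6(4H)-one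
Conditions: KO2CN=NCO2K (excess), AcOH, MeOH/CH2Cl2, 0 °C → rt
Reagents that add atoms: none
Why: Diimide generated in situ should deliver hydrogen to the alkyne and then to the cis-alkene by concerted syn transfer (diimide reduction) and, unlike catalytic hydrogenation, leave the O–O bond, the lactone and the arene untouched; no stereocentre is touched.

**Compound list**

1 | (10-bromodecyl)benzene | BrCCCCCCCCCCc1ccccc1 | starting material
2 | lithium acetylide–ethylenediamine complex | [Li]C#C.NCCN | starting material
3 | 12-phenyldodec-1-yne | C#CCCCCCCCCCCc1ccccc1 | intermediate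
4 | N-methoxy-N-methylacetamide | CC(=O)N(C)OC | starting material
5 | 14-phenyltetradec-3-yn-2-one | CC(=O)C#CCCCCCCCCCCc1ccccc1 | intermediate
6 | 2,2-dimethoxy-14-phenyltetradec-3-yne | CC(OC)(OC)C#CCCCCCCCCCCc1ccccc1 | intermediate
7 | 2-hydroperoxy-2-methoxy-14-phenyltetradec-3-yne (racemic) | CC(OC)(OO)C#CCCCCCCCCCCc1ccccc1 | intermediate
8 | methacrolein (2-methylprop-2-enal) | CC(=C)C=O | starting material
9 | (triphenylphosphoranylidene)acetaldehyde | O=CC=P(c1ccccc1)(c1ccccc1)c1ccccc1 | starting material
10 | (2E)-4-methylpenta-2,4-dienal | CC(=C)/C=C/C=O | intermediate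
11 | (3R)-3-[(2-methoxy-14-phenyltetradec-3-yn-2-yl)peroxy]-4-methylpent-4-enal (both configurations at the ketal carbon) | O=CC[C@@H](OOC(C)(OC)C#CCCCCCCCCCCc1ccccc1)C(C)=C | intermediate
12 | (3R,4aR,7aR)-6-methoxy-3,4a-dimethyl-3-(12-phenyldodec-1-yn-1-yl)hexahydro-3H-furo[3,2-c][1,2]dioxine (cis-fused, both anomers) | C[C@]1(C#CCCCCCCCCCCc2ccccc2)C[C@@]2(C)OC(OC)C[C@H]2OO1 | intermediate
13 | (3R,4aR,7aR)-3,4a-dimethyl-3-(12-phenyldodec-1-yn-1-yl)tetrahydro-3H-furo[3,2-c][1,2]dioxin-6(4H)-one | C[C@]1(C#CCCCCCCCCCCc2ccccc2)C[C@@]2(C)OC(=O)C[C@H]2OO1 | intermediate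
14 | plakortolide K, (3S,4aR,7aR)-3,4a-dimethyl-3-(12-phenyldodecyl)tetrahydro-3H-furo[3,2-c][1,2]dioxin-6(4H)-one | C[C@]1(CCCCCCCCCCCCc2ccccc2)C[C@@]2(C)OC(=O)C[C@H]2OO1 | target

Total step count: 7. Longest linear sequence: 6 steps (1 → 3 → 5 → 7 → 12 → 13 → 14).

**Steps most likely to fail**

Step 5. When the Lewis acid is added, the free aldehyde of 11 may be lost through silyl enol ether formation with β-elimination of the peroxide, or through carbonyl-ene closure onto the isopropenyl group. Residual amine may also blunt the ionization. The fallback sets out from 11 and comes back at 13. The amine-catalysed stage is worked up cold and crude 11 is oxidised at once (NaClO2, NaH2PO4, 2-methyl-2-butene, t-BuOH/H2O) to (3R)-3-[(2-methoxy-14-phenyltetradec-3-yn-2-yl)peroxy]-4-methylpent-4-enoic acid F1, which carries no enolisable aldehyde. F1 is then cyclised with TMSOTf in CH2Cl2 at −78 °C, the C4 cation being captured by the carboxylic acid. This should give 13 directly and makes step 6 unnecessary.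

Step 3. The exchange may run on to the geminal dihydroperoxide, the ketal may revert to the ynone, or hydrogen peroxide may add to the ynone in conjugate fashion. The fallback sets out from 3 and comes back at 7, replacing steps 2 and 3. Sonogashira coupling of 3 with 2-bromopropene (Pd(PPh3)2Cl2, CuI, Et3N) should give (13-methyltetradec-13-en-11-yn-1-yl)benzene F2. Ozonolysis of F2 in MeOH/CH2Cl2 at −78 °C cleaves only the alkene, and the carbonyl oxide formed at the disubstituted carbon is trapped by methanol to give 7.

Step 7. The reduction may stall at the cis-alkene, because diimide disproportionates faster than it reduces the hindered propargylic alkyne. The fallback sets out from 5 and comes back at 14, saturating the chain before any peroxide is present. Ynone 5 is hydrogenated (H2, Pd/C, EtOAc) to 14-phenyltetradecan-2-one F3. F3 is converted as in step 3, through (13,13-dimethoxytetradecyl)benzene F4, into (13-hydroperoxy-13-methoxytetradecyl)benzene F5. F5 and 10 under the conditions of step 5 should give, through (3R)-3-[(2-methoxy-14-phenyltetradecan-2-yl)peroxy]-4-methylpent-4-enal F6, the saturated cyclic acetal (3S,4aR,7aR)-6-methoxy-3,4a-dimethyl-3-(12-phenyldodecyl)hexahydro-3H-furo[3,2-c][1,2]dioxine F7. Jones oxidation of F7 as in step 6 gives 14. The price is a weaker bias at C6 (methyl against a primary alkyl chain), so the C6 epimers would have to be separated.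

Further compounds
F1 | step 5 | (3R)-3-[(2-methoxy-14-phenyltetradec-3-yn-2-yl)peroxy]-4-methylpent-4-enoic acid | OC(=O)C[C@@H](OOC(C)(OC)C#CCCCCCCCCCCc1ccccc1)C(C)=C
F2 | step 3 | (13-methyltetradec-13-en-11-yn-1-yl)benzene | C=C(C)C#CCCCCCCCCCCc1ccccc1
F3 | step 7 | 14-phenyltetradecan-2-one | CC(=O)CCCCCCCCCCCCc1ccccc1
F4 | step 7 | (13,13-dimethoxytetradecyl)benzene | CC(OC)(OC)CCCCCCCCCCCCc1ccccc1
F5 | step 7 | (13-hydroperoxy-13-methoxytetradecyl)benzene | CC(OC)(OO)CCCCCCCCCCCCc1ccccc1
F6 | step 7 | (3R)-3-[(2-methoxy-14-phenyltetradecan-2-yl)peroxy]-4-methylpent-4-enal | O=CC[C@@H](OOC(C)(OC)CCCCCCCCCCCCc1ccccc1)C(C)=C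
F7 | step 7 | (3S,4aR,7aR)-6-methoxy-3,4a-dimethyl-3-(12-phenyldodecyl)hexahydro-3H-furo[3,2-c][1,2]dioxine | C[C@]1(CCCCCCCCCCCCc2ccccc2)C[C@@]2(C)OC(OC)C[C@H]2OO1
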